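**Plan**

1. Naming: unit 1 is the flavanone joined through C3 (locants C2–C8a, 4-hydroxyphenyl at C2); unit 2 is the flavanone joined through C8'' (double-primed locants, 4-methoxyphenyl at C2'').
2. Retrosynthetic cuts, in order: the five O-benzyl groups and a helper tert-butyl ester on C3; the C3–C8'' bond (aryllead arylation of a β-ketoester); ring C of unit 2 at C2''–C3'' and O1''–C8a''; ring C of unit 1 at O1–C2 and C2–C3.
3. Forward order: ring A of unit 2 is dressed from 3,5-difluorophenol (Fries, bromination, O-benzylation, SNAr). Ring C of unit 2 is then annulated in one flask, and C8''–Br becomes C8''–Sn and then C8''–Pb. Ring C of unit 1 is closed separately (Knoevenagel, oxa-Michael). The halves are joined at C3–C8'', then decarboxylated and debenzylated.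
4. Enabling feature: in ring A of unit 2, C8a'' is ortho to C4a'', which carries the C4'' carbonyl. With fluorine on C8a'', the chain C3''–C4''(=O)–C4a''=C8a''–F is a benzo-fused counterpart of a 1-alkoxy-3-silyloxydiene: nucleophilic at C3'', electrophilic at C8a''. It can take up the C=O of 4-methoxybenzaldehyde in a formal [4+2].
5. Stereochemistry: C2'' comes from a catalyst-controlled aldol addition and is retained in the ring closure. C2 comes from a cinchona-thiourea oxa-Michael addition. C3 is set trans to C2 by thermodynamic protonation after decarboxylation.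
6. Helpers: fluorine is the leaving group at C8a''; bromine marks C8''; the C3 ester activates the oxa-Michael step, is the site of arylation, and blocks enolisation until it is removed in step 12.

Key step: step 6

Assumption: rotation about the C3–C8'' bond is taken as fast at room temperature, so the three stereocentres alone define the target.

**Route**

Step 1
Reactants: 1 3,5-difluorophenol
Product: 3 1-(2,4-difluoro-6-hydroxyphenyl)ethanone, via 3,5-difluorophenyl acetate 2 (not isolated)
Conditions: AcCl (1.1 equiv), 60 °C; then AlCl3 (1.8 equiv), neat, 150 °C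
Reagents that add atoms: acetyl chloride, CC(=O)Cl
Why: O-acetylation followed by a high-temperature Fries rearrangement should place the acyl group ortho to oxygen, because the alternative site between the two fluorines is disfavoured and the ortho-hydroxy ketone is stabilised as its aluminium chelate.

Step 2
Reactants: 3 1-(2,4-difluoro-6-hydroxyphenyl)ethanone
Product: 4 1-(3-bromo-2,4-difluoro-6-hydroxyphenyl)ethanone
Conditions: NBS (1.0 equiv), MeCN, 0 → 20 °C
Reagents that add atoms: N-bromosuccinimide, O=C1CCC(=O)N1Br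
Why: Electrophilic aromatic bromination is expected para to the phenolic oxygen, as in the para-selective halogenation of 3-fluoro- and 3,5-difluorophenols, which puts bromine on the carbon that becomes C8''.

Step 3
Reactants: 4 1-(3-bromo-2,4-difluoro-6-hydroxyphenyl)ethanone
Product: 5 1-[6-(benzyloxy)-3-bromo-2,4-difluorophenyl]ethanone
Conditions: BnBr, K2CO3, DMF, 50 °C
Reagents that add atoms: benzyl bromide, BrCc1ccccc1
Why: Williamson etherification of the chelated phenol protects the oxygen that becomes O5'' and restores the ring's reactivity towards SNAr.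

Step 4
Reactants: 5 1-[6-(benzyloxy)-3-bromo-2,4-difluorophenyl]ethanone
Product: 6 1-[4,6-bis(benzyloxy)-3-bromo-2-fluorophenyl]ethanone
Conditions: BnOH (1.05 equiv), Cs2CO3, DMSO, 25 °C
Reagents that add atoms: benzyl alcohol, OCc1ccccc1
Why: SNAr by benzyl oxide should take the fluorine para to the acetyl group (flanked by H and Br) in preference to the ortho fluorine buried between acetyl and bromine, helped by a polar non-chelating medium, so the surviving C–F bond is the future C8a''.

Step 5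
Reactants: 6 1-[4,6-bis(benzyloxy)-3-bromo-2-fluorophenyl]ethanone
Product: 7 {[1-(4,6-bis(benzyloxy)-3-bromo-2-fluorophenyl)ethenyl]oxy}(trimethyl)silane
Conditions: LiN(SiMe3)2, Me3SiCl, THF, −78 → 0 °C
Reagents that add atoms: chlorotrimethylsilane, C[Si](C)(C)Cl
Why: Deprotonation of the only enolisable position and O-silylation gives the silyl enol ether, with the aryl halides inert at this temperature.

Step 6
Reactants: 7 {[1-(4,6-bis(benzyloxy)-3-bromo-2-fluorophenyl)ethenyl]oxy}(trimethyl)silane; 8 4-methoxybenzaldehyde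
Product: 10 (2S)-5,7-bis(benzyloxy)-8-bromo-2-(4-methoxyphenyl)-2,3-dihydro-4H-chromen-4-one, via silyl aldol adduct 9 (not isolated)
Conditions: (R)-2-butyl-4-(1H-indol-3-ylmethyl)-3-(4-methylphenylsulfonyl)-1,3,2-oxazaborolidin-5-one (20 mol%), EtCN, −78 °C; then CsF (1.5 equiv), 18-crown-6 (0.2 equiv), DMF, −40 → 20 °C; AcOH quench
Reagents that add atoms: none
Why: Proposed new method: a Lewis-acid-catalysed Mukaiyama aldol addition of the enol silane carbon C3'' to the boron-bound aldehyde forms C2''–C3'' and moves the silyl group to the new oxygen; fluoride then frees the alkoxide, which adds to the acyl-activated C8a''–F carbon and expels fluoride through a Meisenheimer intermediate, and the expelled fluoride desilylates the next molecule of 9. The closest known reaction types are the oxazaborolidinone-catalysed Mukaiyama aldol of aryl methyl ketone enol silanes, the Danishefsky-type aldol–cyclisation route to dihydropyranones, and the SNAr closure of o-fluoroaryl β-dicarbonyl compounds to chromones; their merger in one flask with relay of the leaving fluoride is the untested part. Ring C of unit 2 closes by a 6-endo-trig addition–elimination at C8a''. C2'' is set in the aldol by the catalyst, whose antipode is chosen to expose the Si face of the aldehyde (the mirror-image catalyst is used if the sense on this substrate is reversed), and it is retained because the C2''–O bond is never broken. The step needs the alkoxide to cyclise faster than it undergoes retro-aldol cleavage or β-elimination, which the ortho acyl and ortho bromine activation of the C–F bond, the six-membered transition state and the low temperature should secure; regiochemistry is fixed because only one fluorine remains ortho to the ketone.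

Step 7
Reactants: 10 (2S)-5,7-bis(benzyloxy)-8-bromo-2-(4-methoxyphenyl)-2,3-dihydro-4H-chromen-4-one
Product: 11 (2S)-5,7-bis(benzyloxy)-2-(4-methoxyphenyl)-8-(trimethylstannyl)-2,3-dihydro-4H-chromen-4-one
Conditions: Me3SnSnMe3 (1.5 equiv), Pd(PPh3)4 (10 mol%), toluene, 100 °C
Reagents that add atoms: hexamethylditin, C[Sn](C)(C)[Sn](C)(C)C
Why: Palladium-catalysed stannylation of the aryl bromide with a distannane gives the aryl–tin bond needed for tin–lead exchange under neutral conditions that leave C2'' untouched.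

Step 8
Reactants: 12 1-[2,4-bis(benzyloxy)-6-hydroxyphenyl]ethanone
Product: 13 tert-butyl 3-[2,4-bis(benzyloxy)-6-hydroxyphenyl]-3-oxopropanoate
Conditions: LiN(SiMe3)2 (3.2 equiv), THF, −78 °C; Boc2O (1.1 equiv), −78 → 0 °C; aq. HCl
Reagents that add atoms: di-tert-butyl dicarbonate, CC(C)(C)OC(=O)OC(=O)OC(C)(C)C
Why: Claisen-type C-acylation of the ketone enolate of the dianion (any O-carbonate should shift O→C under the excess base, Baker–Venkataraman fashion) gives the tert-butyl β-ketoester, whose bulk suppresses lactonisation to a 4-hydroxycoumarin.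

Step 9
Reactants: 13 tert-butyl 3-[2,4-bis(benzyloxy)-6-hydroxyphenyl]-3-oxopropanoate; 14 4-(benzyloxy)benzaldehyde
Product: 15 tert-butyl 2-[2,4-bis(benzyloxy)-6-hydroxybenzoyl]-3-[4-(benzyloxy)phenyl]prop-2-enoate (E/Z mixture)
Conditions: piperidine (10 mol%), AcOH (10 mol%), toluene, 4 Å MS, 20 °C
Reagents that add atoms: none
Why: Knoevenagel condensation of the active methylene with the aldehyde forms the C2–C3 bond as an alkylidene β-ketoester, which should be kept at room temperature to limit uncatalysed ring closure.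

Step 10
Reactants: 15 tert-butyl 2-[2,4-bis(benzyloxy)-6-hydroxybenzoyl]-3-[4-(benzyloxy)phenyl]prop-2-enoate
Product: 16 tert-butyl (2R)-5,7-bis(benzyloxy)-2-[4-(benzyloxy)phenyl]-4-oxo-3,4-dihydro-2H-chromene-3-carboxylate
Conditions: 1-[3,5-bis(trifluoromethyl)phenyl]-3-(9-epi-6'-methoxycinchonan-9-yl)thiourea (10 mol%; quinidine- or quinine-derived, chosen for the C2 configuration), toluene, −25 °C
Reagents that add atoms: none
Why: The bifunctional thiourea–quinuclidine catalyst binds the β-dicarbonyl unit and delivers the phenol to one face of the alkylidene in an enantioselective 6-endo-trig oxa-Michael addition that sets C2; the pseudoenantiomer that gives 16 is found by trial on this substrate.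

Step 11
Reactants: 11 (2S)-5,7-bis(benzyloxy)-2-(4-methoxyphenyl)-8-(trimethylstannyl)-2,3-dihydro-4H-chromen-4-one; 16 tert-butyl (2R)-5,7-bis(benzyloxy)-2-[4-(benzyloxy)phenyl]-4-oxo-3,4-dihydro-2H-chromene-3-carboxylate
Product: 18 tert-butyl (2S)-5,7-bis(benzyloxy)-3-[(2S)-5,7-bis(benzyloxy)-2-(4-methoxyphenyl)-4-oxo-3,4-dihydro-2H-chromen-8-yl]-2-[4-(benzyloxy)phenyl]-4-oxo-3,4-dihydro-2H-chromene-3-carboxylate, via aryllead triacetate 17 (not isolated)
Conditions: Pb(OAc)4 (1.05 equiv), Hg(OAc)2 (5 mol%), CHCl3, 40 °C; then 16 (0.9 equiv), pyridine (3 equiv), CHCl3, 40 °C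
Reagents that add atoms: none
Why: Tin–lead exchange gives the aryllead triacetate, which C-arylates the β-ketoester by ligand coupling at tetravalent lead (Pinhey arylation), a reaction known to transfer 2,6-dioxygenated aryl groups and to build quaternary centres; C3 is then no longer enolisable, so C2 is locked, and any minor enantiomer of either partner ends up in a separable diastereomer.

Step 12
Reactants: 18 tert-butyl (2S)-5,7-bis(benzyloxy)-3-[(2S)-5,7-bis(benzyloxy)-2-(4-methoxyphenyl)-4-oxo-3,4-dihydro-2H-chromen-8-yl]-2-[4-(benzyloxy)phenyl]-4-oxo-3,4-dihydro-2H-chromene-3-carboxylate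
Product: 20 (2R,3S)-5,7-bis(benzyloxy)-3-[(2S)-5,7-bis(benzyloxy)-2-(4-methoxyphenyl)-4-oxo-3,4-dihydro-2H-chromen-8-yl]-2-[4-(benzyloxy)phenyl]-2,3-dihydro-4H-chromen-4-one, via β-keto acid 19 (not isolated)
Conditions: TsOH·H2O (1 equiv), toluene, 80 °C
Reagents that add atoms: none
Why: Acid cleavage of the tert-butyl ester and decarboxylation of the β-keto acid through its enol, followed by protonation at C3 under thermodynamic control, should give the 2,3-trans diequatorial isomer (2R,3S) without touching C2 or C2''.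

Step 13
Reactants: 20 (2R,3S)-5,7-bis(benzyloxy)-3-[(2S)-5,7-bis(benzyloxy)-2-(4-methoxyphenyl)-4-oxo-3,4-dihydro-2H-chromen-8-yl]-2-[4-(benzyloxy)phenyl]-2,3-dihydro-4H-chromen-4-one
Product: 21 (2R,3S)-5,7-dihydroxy-3-[(2S)-5,7-dihydroxy-2-(4-methoxyphenyl)-4-oxo-3,4-dihydro-2H-chromen-8-yl]-2-(4-hydroxyphenyl)-2,3-dihydro-4H-chromen-4-one
Conditions: H2 (1 atm), 10% Pd/C, EtOAc–MeOH 1:1, 20 °C
Reagents that add atoms: none
Why: Neutral hydrogenolysis should remove the five benzyl ethers while leaving the aryl methyl ether, both ketones and the base-sensitive stereocentres unchanged.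

**Compound list**

1 | 3,5-difluorophenol | Oc1cc(F)cc(F)c1 | starting material
2 | 3,5-difluorophenyl acetate | CC(=O)Oc1cc(F)cc(F)c1 | intermediate
3 | 1-(2,4-difluoro-6-hydroxyphenyl)ethanone | CC(=O)c1c(O)cc(F)cc1F | intermediate
4 | 1-(3-bromo-2,4-difluoro-6-hydroxyphenyl)ethanone | CC(=O)c1c(O)cc(F)c(Br)c1F | intermediate
5 | 1-[6-(benzyloxy)-3-bromo-2,4-difluorophenyl]ethanone | CC(=O)c1c(OCc2ccccc2)cc(F)c(Br)c1F | intermediate
6 | 1-[4,6-bis(benzyloxy)-3-bromo-2-fluorophenyl]ethanone | CC(=O)c1c(OCc2ccccc2)cc(OCc2ccccc2)c(Br)c1F | intermediate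
7 | {[1-(4,6-bis(benzyloxy)-3-bromo-2-fluorophenyl)ethenyl]oxy}(trimethyl)silane | C=C(O[Si](C)(C)C)c1c(OCc2ccccc2)cc(OCc2ccccc2)c(Br)c1F | intermediate
8 | 4-methoxybenzaldehyde | COc1ccc(C=O)cc1 | starting material
9 | (3S)-1-[4,6-bis(benzyloxy)-3-bromo-2-fluorophenyl]-3-(4-methoxyphenyl)-3-[(trimethylsilyl)oxy]propan-1-one | COc1ccc([C@H](CC(=O)c2c(OCc3ccccc3)cc(OCc3ccccc3)c(Br)c2F)O[Si](C)(C)C)cc1 | intermediate
10 | (2S)-5,7-bis(benzyloxy)-8-bromo-2-(4-methoxyphenyl)-2,3-dihydro-4H-chromen-4-one | COc1ccc([C@@H]2CC(=O)c3c(OCc4ccccc4)cc(OCc4ccccc4)c(Br)c3O2)cc1 | intermediate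
11 | (2S)-5,7-bis(benzyloxy)-2-(4-methoxyphenyl)-8-(trimethylstannyl)-2,3-dihydro-4H-chromen-4-one | COc1ccc([C@@H]2CC(=O)c3c(OCc4ccccc4)cc(OCc4ccccc4)c([Sn](C)(C)C)c3O2)cc1 | intermediate
12 | 1-[2,4-bis(benzyloxy)-6-hydroxyphenyl]ethanone | CC(=O)c1c(O)cc(OCc2ccccc2)cc1OCc1ccccc1 | starting material
13 | tert-butyl 3-[2,4-bis(benzyloxy)-6-hydroxyphenyl]-3-oxopropanoate | CC(C)(C)OC(=O)CC(=O)c1c(O)cc(OCc2ccccc2)cc1OCc1ccccc1 | intermediate
14 | 4-(benzyloxy)benzaldehyde | O=Cc1ccc(OCc2ccccc2)cc1 | starting material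
15 | tert-butyl 2-[2,4-bis(benzyloxy)-6-hydroxybenzoyl]-3-[4-(benzyloxy)phenyl]prop-2-enoate (E/Z mixture) | CC(C)(C)OC(=O)C(=Cc1ccc(OCc2ccccc2)cc1)C(=O)c1c(O)cc(OCc2ccccc2)cc1OCc1ccccc1 | intermediate
16 | tert-butyl (2R)-5,7-bis(benzyloxy)-2-[4-(benzyloxy)phenyl]-4-oxo-3,4-dihydro-2H-chromene-3-carboxylate (C3 epimers and enol in equilibrium; C3 left undefined) | CC(C)(C)OC(=O)C1C(=O)c2c(OCc3ccccc3)cc(OCc3ccccc3)cc2O[C@H]1c1ccc(OCc2ccccc2)cc1 | intermediate
17 | [(2S)-5,7-bis(benzyloxy)-2-(4-methoxyphenyl)-4-oxo-3,4-dihydro-2H-chromen-8-yl]lead triacetate | COc1ccc([C@@H]2CC(=O)c3c(OCc4ccccc4)cc(OCc4ccccc4)c([Pb](OC(C)=O)(OC(C)=O)OC(C)=O)c3O2)cc1 | intermediate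
18 | tert-butyl (2S)-5,7-bis(benzyloxy)-3-[(2S)-5,7-bis(benzyloxy)-2-(4-methoxyphenyl)-4-oxo-3,4-dihydro-2H-chromen-8-yl]-2-[4-(benzyloxy)phenyl]-4-oxo-3,4-dihydro-2H-chromene-3-carboxylate (C2 of unit 1 has the same spatial arrangement as in 16; the descriptor changes because the quaternary C3 now outranks the aryl group; C3 not assigned as it is lost in step 12) | COc1ccc([C@@H]2CC(=O)c3c(OCc4ccccc4)cc(OCc4ccccc4)c(C4(C(=O)OC(C)(C)C)C(=O)c5c(OCc6ccccc6)cc(OCc6ccccc6)cc5O[C@H]4c4ccc(OCc5ccccc5)cc4)c3O2)cc1 | intermediate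
19 | (2S)-5,7-bis(benzyloxy)-3-[(2S)-5,7-bis(benzyloxy)-2-(4-methoxyphenyl)-4-oxo-3,4-dihydro-2H-chromen-8-yl]-2-[4-(benzyloxy)phenyl]-4-oxo-3,4-dihydro-2H-chromene-3-carboxylic acid (C3 not assigned) | COc1ccc([C@@H]2CC(=O)c3c(OCc4ccccc4)cc(OCc4ccccc4)c(C4(C(=O)O)C(=O)c5c(OCc6ccccc6)cc(OCc6ccccc6)cc5O[C@H]4c4ccc(OCc5ccccc5)cc4)c3O2)cc1 | intermediate
20 | (2R,3S)-5,7-bis(benzyloxy)-3-[(2S)-5,7-bis(benzyloxy)-2-(4-methoxyphenyl)-4-oxo-3,4-dihydro-2H-chromen-8-yl]-2-[4-(benzyloxy)phenyl]-2,3-dihydro-4H-chromen-4-one | COc1ccc([C@@H]2CC(=O)c3c(OCc4ccccc4)cc(OCc4ccccc4)c([C@@H]4C(=O)c5c(OCc6ccccc6)cc(OCc6ccccc6)cc5O[C@H]4c4ccc(OCc5ccccc5)cc4)c3O2)cc1 | intermediate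
21 | (2R,3S)-5,7-dihydroxy-3-[(2S)-5,7-dihydroxy-2-(4-methoxyphenyl)-4-oxo-3,4-dihydro-2H-chromen-8-yl]-2-(4-hydroxyphenyl)-2,3-dihydro-4H-chromen-4-one | COc1ccc([C@@H]2CC(=O)c3c(O)cc(O)c([C@@H]4C(=O)c5c(O)cc(O)cc5O[C@H]4c4ccc(O)cc4)c3O2)cc1 | target

**Step count and risks**

Total steps: 13. Longest linear sequence: 10 (steps 1–7, then 11–13); steps 8–10 form the second branch.

Steps most likely to fail:

- **Step 6.** Once freed by fluoride, the alkoxide may revert to enolate and aldehyde (retro-aldol) or lose its oxygen by β-elimination faster than it attacks the C–F carbon, which would erode the enantiomeric purity at C2'' or divert material to an open-chain enone. The fallback uses known chemistry and forms the C2''–aryl bond instead. It sets out from 6: Claisen formylation (HCO2Et, NaH, THF, 0 → 20 °C) gives 3-[4,6-bis(benzyloxy)-3-bromo-2-fluorophenyl]-3-oxopropanal F1 as its sodium enolate, which on warming in DMF should close by SNAr of the enolate oxygen on the C–F carbon to 5,7-bis(benzyloxy)-8-bromo-4H-chromen-4-one F2. Enantioselective conjugate addition of 4-methoxyphenylboronic acid to F2 (Pd(OCOCF3)2, the antipode of 4-tert-butyl-2-(pyridin-2-yl)-4,5-dihydrooxazole that gives the 2S series, NH4PF6, H2O, ClCH2CH2Cl, 60 °C) then comes back to the route at 10.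

- **Step 11.** Ligand coupling at lead may stall against the congestion of a fully substituted C3 flanked by the C2 aryl group and the tert-butyl ester, and pyridine may open ring C of 16 by retro-oxa-Michael before arylation and so erode C2. The fallback sets out from 13 and from 17 (generated from 11 as in step 11). Arylation of the unhindered methylene of 13 (pyridine, CHCl3, 40 °C) gives tert-butyl 3-[2,4-bis(benzyloxy)-6-hydroxyphenyl]-2-[(2S)-5,7-bis(benzyloxy)-2-(4-methoxyphenyl)-4-oxo-3,4-dihydro-2H-chromen-8-yl]-3-oxopropanoate F3. Acid decarboxylation (TsOH·H2O, toluene, 80 °C) gives the deoxybenzoin 1-[2,4-bis(benzyloxy)-6-hydroxyphenyl]-2-[(2S)-5,7-bis(benzyloxy)-2-(4-methoxyphenyl)-4-oxo-3,4-dihydro-2H-chromen-8-yl]ethanone F4. The classical condensation of F4 with 14 (piperidine cat., EtOH, 60 °C, kept short to spare C2'') should give the 2,3-trans-diarylchromanone as 20 together with its (2S,3R,2''S) diastereomer F5. These are to be separated by chromatography or crystallisation, and the route is rejoined at 20.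

- **Step 7.** Oxidative addition into the C–Br bond flanked by two oxygen substituents may be slow, with competing protodebromination, and the electron-rich aryl stannane may lose tin on silica. The fallback sets out from 10: borylation with pinacolborane (Pd(OAc)2, SPhos, Et3N, dioxane, 80 °C) gives (2S)-5,7-bis(benzyloxy)-2-(4-methoxyphenyl)-8-(4,4,5,5-tetramethyl-1,3,2-dioxaborolan-2-yl)-2,3-dihydro-4H-chromen-4-one F6. Cleavage of the pinacol ester (NaIO4, NH4OAc, acetone–water) gives the boronic acid [(2S)-5,7-bis(benzyloxy)-2-(4-methoxyphenyl)-4-oxo-3,4-dihydro-2H-chromen-8-yl]boronic acid F7. Boron–lead exchange (Pb(OAc)4, Hg(OAc)2 cat., CHCl3, 40 °C) then comes back to the route at 17 inside step 11.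

**Further compounds**

F1 | step 6 | 3-[4,6-bis(benzyloxy)-3-bromo-2-fluorophenyl]-3-oxopropanal | O=CCC(=O)c1c(OCc2ccccc2)cc(OCc2ccccc2)c(Br)c1F
F2 | step 6 | 5,7-bis(benzyloxy)-8-bromo-4H-chromen-4-one | O=c1ccoc2c(Br)c(OCc3ccccc3)cc(OCc3ccccc3)c12
F3 | step 11 | tert-butyl 3-[2,4-bis(benzyloxy)-6-hydroxyphenyl]-2-[(2S)-5,7-bis(benzyloxy)-2-(4-methoxyphenyl)-4-oxo-3,4-dihydro-2H-chromen-8-yl]-3-oxopropanoate | COc1ccc([C@@H]2CC(=O)c3c(OCc4ccccc4)cc(OCc4ccccc4)c(C(C(=O)OC(C)(C)C)C(=O)c4c(O)cc(OCc5ccccc5)cc4OCc4ccccc4)c3O2)cc1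
F4 | step 11 | 1-[2,4-bis(benzyloxy)-6-hydroxyphenyl]-2-[(2S)-5,7-bis(benzyloxy)-2-(4-methoxyphenyl)-4-oxo-3,4-dihydro-2H-chromen-8-yl]ethanone | COc1ccc([C@@H]2CC(=O)c3c(OCc4ccccc4)cc(OCc4ccccc4)c(CC(=O)c4c(O)cc(OCc5ccccc5)cc4OCc4ccccc4)c3O2)cc1
F5 | step 11 | (2S,3R)-5,7-bis(benzyloxy)-3-[(2S)-5,7-bis(benzyloxy)-2-(4-methoxyphenyl)-4-oxo-3,4-dihydro-2H-chromen-8-yl]-2-[4-(benzyloxy)phenyl]-2,3-dihydro-4H-chromen-4-one | COc1ccc([C@@H]2CC(=O)c3c(OCc4ccccc4)cc(OCc4ccccc4)c([C@H]4C(=O)c5c(OCc6ccccc6)cc(OCc6ccccc6)cc5O[C@@H]4c4ccc(OCc5ccccc5)cc4)c3O2)cc1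
F6 | step 7 | (2S)-5,7-bis(benzyloxy)-2-(4-methoxyphenyl)-8-(4,4,5,5-tetramethyl-1,3,2-dioxaborolan-2-yl)-2,3-dihydro-4H-chromen-4-one | COc1ccc([C@@H]2CC(=O)c3c(OCc4ccccc4)cc(OCc4ccccc4)c(B4OC(C)(C)C(C)(C)O4)c3O2)cc1
F7 | step 7 | [(2S)-5,7-bis(benzyloxy)-2-(4-methoxyphenyl)-4-oxo-3,4-dihydro-2H-chromen-8-yl]boronic acid | COc1ccc([C@@H]2CC(=O)c3c(OCc4ccccc4)cc(OCc4ccccc4)c(B(O)O)c3O2)cc1
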